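**Overview**

1. Retrosynthetic cuts, in order: the bond from the seven-ring methine (CH–4-hydroxyphenyl) to ring A, then the indane C1–C2 bond, with the ring B oxygen re-bonded to indane C2; after that the ring B–acyl bond, the C2–C3 bond of the dihydrobenzofuran so revealed, the ring B–C3 bond and the stilbene C=C.
2. Enabling feature: on the central resorcinol ring B, the free phenol oxygen ortho to indane C3 (CH–3,5-dihydroxyphenyl) stands 1,5 to indane C2 (CH–4-hydroxyphenyl). The target therefore hides a 2,3-diaryl-2,3-dihydrobenzofuran whose next two ring B carbons carry a 4-hydroxystyryl group (indane C1 plus the methine) and the ring A aroyl group (the ketone), so that ether leaving group, olefin and terminating arene sit on three neighbouring ring B carbons.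
3. Forward: ring B is built as a dibromostilbene, joined to the sulfonate-protected resorcinol aldehyde and oxidised; the methyl ether beside the ketone is exchanged for a 4-methoxybenzyl ether; the dihydrobenzofuran ring is closed first by carbene C–H insertion; ring A is then attached by acylation.
4. One Lewis acid operation opens the furan and closes the cyclopentane and, directly after it, the cycloheptenone; sulfonate cleavage and demethylation finish the route.
5. Stereochemistry: indane C3 comes from the insertion catalysed by Rh2(PTAD)4; indane C2, indane C1 and the methine are relayed from it in the cascade (all-trans indane, anti hydrogens across the C1–methine bond); the furan C2 centre is sacrificial.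

Key step: step 11

Assumption: Rh2(PTAD)4 is used as whichever catalyst antipode gives the (3S) centre of 15.

**Route**

Step 1
Reactants: 1 3,5-dimethoxybenzaldehyde
Product: 2 2,6-dibromo-3,5-dimethoxybenzaldehyde
Conditions: Br2 (2.2 equiv), AcOH, rt
Reagents that add atoms: bromine, BrBr
Why: Electrophilic aromatic bromination should occur twice at the two equivalent positions that are ortho to one methoxy group and para to the other (C2 and C6), the position between the two methoxy groups being the more hindered one.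

Step 2
Reactants: 2 2,6-dibromo-3,5-dimethoxybenzaldehyde; 3 diethyl (4-methoxybenzyl)phosphonate
Product: 4 (E)-2,6-dibromo-3,5-dimethoxy-4'-methoxystilbene
Conditions: KOt-Bu (1.2 equiv), THF, 0 °C to rt; dilute aq. HCl quench
Reagents that add atoms: none
Why: The Horner–Wadsworth–Emmons reaction of the stabilised benzylic phosphonate anion with the aryl aldehyde should give the (E)-stilbene through the thermodynamically preferred anti oxaphosphetane.

Step 3
Reactants: 5 3,5-dihydroxybenzaldehyde
Product: 6 3,5-bis(tosyloxy)benzaldehyde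
Conditions: TsCl (2.2 equiv), Et3N, DMAP (cat.), CH2Cl2, 0 °C to rt
Reagents that add atoms: p-toluenesulfonyl chloride, Cc1ccc(cc1)S(=O)(=O)Cl
Why: Sulfonylation of both phenols under standard amine/DMAP conditions installs electron-withdrawing groups that tolerate organolithium, boron halide and carbene chemistry and keep this ring a poor Friedel–Crafts partner until step 12.

Step 4
Reactants: 4 (E)-2,6-dibromo-3,5-dimethoxy-4'-methoxystilbene; 6 3,5-bis(tosyloxy)benzaldehyde
Product: 8 racemic (E)-[3-bromo-4,6-dimethoxy-2-(4-methoxystyryl)phenyl][3,5-bis(tosyloxy)phenyl]methanol, via aryllithium 7 (not isolated)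
Conditions: n-BuLi (1.0 equiv), THF, −78 °C; then 6, −78 °C; H2O quench
Reagents that add atoms: none
Why: Bromine–lithium exchange with one equivalent of n-BuLi is fast at −78 °C and stops after one bromine, and the aryllithium should add to the aldehyde (1,2-addition) far faster than it attacks sulfonate sulfur; the new carbinol centre is racemic and is erased in step 5.

Step 5
Reactants: 8 racemic (E)-[3-bromo-4,6-dimethoxy-2-(4-methoxystyryl)phenyl][3,5-bis(tosyloxy)phenyl]methanol
Product: 9 (E)-[3-bromo-4,6-dimethoxy-2-(4-methoxystyryl)phenyl][3,5-bis(tosyloxy)phenyl]methanone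
Conditions: Dess–Martin periodinane, pyridine, CH2Cl2, 0 °C to rt
Reagents that add atoms: none
Why: Dess–Martin oxidation of the diaryl carbinol runs under pyridine-buffered, non-acidic conditions, which should keep the ionisable doubly benzylic alcohol from cyclising onto the neighbouring styrene.

Step 6
Reactants: 9 (E)-[3-bromo-4,6-dimethoxy-2-(4-methoxystyryl)phenyl][3,5-bis(tosyloxy)phenyl]methanone
Product: 10 (E)-[3-bromo-6-hydroxy-4-methoxy-2-(4-methoxystyryl)phenyl][3,5-bis(tosyloxy)phenyl]methanone
Conditions: BCl3 (1.2 equiv), CH2Cl2, −78 to 0 °C; aq. work-up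
Reagents that add atoms: none
Why: In this chelation-directed ether cleavage, BCl3 held between the ketone oxygen and the ortho methoxy oxygen should remove only that methyl group, while the three methyl ethers without a neighbouring carbonyl group and the sulfonates are left alone at low temperature.

Step 7
Reactants: 10 (E)-[3-bromo-6-hydroxy-4-methoxy-2-(4-methoxystyryl)phenyl][3,5-bis(tosyloxy)phenyl]methanone; 11 4-methoxybenzyl chloride
Product: 12 (E)-[3-bromo-4-methoxy-6-(4-methoxybenzyloxy)-2-(4-methoxystyryl)phenyl][3,5-bis(tosyloxy)phenyl]methanone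
Conditions: K2CO3, n-Bu4NI (cat.), DMF, 40 °C
Reagents that add atoms: none
Why: Williamson etherification of the phenoxide with the reactive benzylic chloride (iodide catalysis) places the benzylic C–H bonds that the carbene will insert into five atoms from the ketone carbon.

Step 8
Reactants: 12 (E)-[3-bromo-4-methoxy-6-(4-methoxybenzyloxy)-2-(4-methoxystyryl)phenyl][3,5-bis(tosyloxy)phenyl]methanone
Product: 13 N-unsubstituted hydrazone of ketone 12 (mixture of C=N isomers)
Conditions: N2H4·H2O (10 equiv), AcOH (cat.), EtOH, 80 °C, sealed tube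
Reagents that add atoms: hydrazine (used as its hydrate), NN
Why: Acid-catalysed condensation of the diaryl ketone with a large excess of hydrazine should give the free hydrazone and suppress azine formation, and both C=N isomers lead to the same diazo compound.

Step 9
Reactants: 13 N-unsubstituted hydrazone of ketone 12
Product: 15 cis-(2R,3S)-5-bromo-6-methoxy-2-(4-methoxyphenyl)-4-[(E)-4-methoxystyryl]-3-[3,5-bis(tosyloxy)phenyl]-2,3-dihydrobenzofuran, via diazo compound 14 (not isolated)
Conditions: MnO2 (activated, 8 equiv), CH2Cl2, 0 °C; then the appropriate enantiomer of Rh2(PTAD)4 (dirhodium tetrakis[(1-adamantyl)(N-phthalimido)acetate], 1 mol %), 0 °C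
Reagents that add atoms: none
Why: Dehydrogenation of the hydrazone by MnO2 gives the diaryldiazomethane, whose donor/donor carbene on divalent rhodium should undergo enantioselective intramolecular 1,5 C–H insertion into the benzylic ether C–H bond, the chiral carboxylate ligands setting C3 (S) and the concerted insertion giving the cis-2,3-diaryl isomer (C2 R, a centre given up in step 11), while the two ortho substituents twist ring B out of conjugation with the diazo carbon and so disfavour its cyclisation onto the styryl group.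

Step 10
Reactants: 15 cis-(2R,3S)-5-bromo-6-methoxy-2-(4-methoxyphenyl)-4-[(E)-4-methoxystyryl]-3-[3,5-bis(tosyloxy)phenyl]-2,3-dihydrobenzofuran; 16 3,5-dimethoxybenzoyl chloride
Product: 18 cis-(2R,3S)-5-(3,5-dimethoxybenzoyl)-6-methoxy-2-(4-methoxyphenyl)-4-[(E)-4-methoxystyryl]-3-[3,5-bis(tosyloxy)phenyl]-2,3-dihydrobenzofuran, via aryllithium 17 (not isolated)
Conditions: n-BuLi (1.05 equiv), THF, −78 °C, 5 min; then cannulation into 16 (2 equiv), THF, −78 °C
Reagents that add atoms: none
Why: Bromine–lithium exchange should outrun attack on the sulfonates at −78 °C, and inverse addition of the doubly ortho-substituted aryllithium to an excess of the aroyl chloride (acylation of an organolithium) should stop at the ketone because the hindered diaryl ketone resists a second addition.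

Step 11
Reactants: 18 cis-(2R,3S)-5-(3,5-dimethoxybenzoyl)-6-methoxy-2-(4-methoxyphenyl)-4-[(E)-4-methoxystyryl]-3-[3,5-bis(tosyloxy)phenyl]-2,3-dihydrobenzofuran
Product: 21 target pentamethyl ether bis-tosylate (free ring B phenol ortho to indane C3; methine S; indane 1R,2S,3S), via ring-opened cation 19 (not isolated), via indanyl cation 20 (not isolated)
Conditions: BF3·OEt2 (3 equiv), CH2Cl2, −78 to −20 °C; then H2O
Reagents that add atoms: none
Why: BF3 binds the furan oxygen and heterolysis of the C2–O bond (helped by the 4-methoxyphenyl group on C2 and by the aroyl group para to the departing oxygen) gives benzylic cation 19, which is attacked by the styryl carbon attached to ring B so that the charge moves to the other styryl carbon (4-methoxybenzylic cation 20), and this is intercepted by the ring A carbon ortho to the carbonyl group (ortho and para to the two methoxy groups), the proton lost from ring A ending on the ring B phenol. The closest known reaction types are the acid-induced conversion of 2,3-diaryl-4-styryl-2,3-dihydrobenzofurans of the ε-viniferin class into indanes of the ampelopsin D and F class, and cationic Friedel–Crafts closures of seven-membered rings in resveratrol oligomers. The cyclopentane closes by a 5-exo-trig cation–olefin cyclisation (new C2–C1 bond) and the cycloheptenone by an intramolecular Friedel–Crafts alkylation in which the attacked ring A bond lies inside the new seven-membered ring (new methine–ring A bond). Indane C3 is untouched; the planar C2 cation should be attacked on the face that puts its 4-methoxyphenyl group trans to the C3 aryl group, the (E)-alkene then places the C1 side chain trans to the C2 aryl group, and ring A should add to the face of cation 20 that is away from the C2 aryl group with the two hydrogens anti across the C1–methine bond, which gives the S methine. The step needs termination on ring A and not on the C3 aryl ring, which sits cis to the cationic side chain and would give a bicyclo[3.2.1]octane; the two tosylates make that ring too electron poor to compete, and the aprotic Lewis acid ionises the ether before the stilbene can be protonated.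

Step 12
Reactants: 21 target pentamethyl ether bis-tosylate
Product: 22 target pentamethyl ether (three free phenols: ring B and both positions of the 3,5-dihydroxyphenyl group; methine S; indane 1R,2S,3S)
Conditions: KOH (10 equiv), MeOH/THF, 60 °C, argon; then dilute aq. HCl
Reagents that add atoms: none
Why: Alkaline cleavage of aryl sulfonates by attack of hydroxide at sulfur should free both phenols, while the non-enolisable diaryl ketone, the methyl ethers and the benzylic stereocentres (none acidic enough for KOH) are unaffected.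

Step 13
Reactants: 22 target pentamethyl ether
Product: 23 CNP0116600.1 (methine S; indane 1R,2S,3S)
Conditions: BBr3 (15 equiv), CH2Cl2, −78 °C to rt; then H2O, 0 °C
Reagents that add atoms: none
Why: Cleavage of all five aryl methyl ethers by BBr3 (Lewis-acid ether cleavage, the usual last step for methylated resveratrol oligomers) touches no stereocentre, so the configuration of 22 should be carried into the target.

**Compound list**

1 | 3,5-dimethoxybenzaldehyde | COc1cc(C=O)cc(OC)c1 | starting material
2 | 2,6-dibromo-3,5-dimethoxybenzaldehyde | COc1cc(OC)c(Br)c(C=O)c1Br | intermediate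
3 | diethyl (4-methoxybenzyl)phosphonate | CCOP(=O)(Cc1ccc(OC)cc1)OCC | starting material
4 | (E)-2,6-dibromo-3,5-dimethoxy-4'-methoxystilbene | COc1ccc(/C=C/c2c(Br)c(OC)cc(OC)c2Br)cc1 | intermediate
5 | 3,5-dihydroxybenzaldehyde | O=Cc1cc(O)cc(O)c1 | starting material
6 | 3,5-bis(tosyloxy)benzaldehyde | O=Cc1cc(OS(=O)(=O)c2ccc(C)cc2)cc(OS(=O)(=O)c2ccc(C)cc2)c1 | intermediate
7 | (E)-3-bromo-4,6-dimethoxy-2-(4-methoxystyryl)phenyllithium (not isolated) | COc1ccc(/C=C/c2c(Br)c(OC)cc(OC)c2[Li])cc1 | intermediate
8 | racemic (E)-[3-bromo-4,6-dimethoxy-2-(4-methoxystyryl)phenyl][3,5-bis(tosyloxy)phenyl]methanol | COc1ccc(/C=C/c2c(Br)c(OC)cc(OC)c2C(O)c2cc(OS(=O)(=O)c3ccc(C)cc3)cc(OS(=O)(=O)c3ccc(C)cc3)c2)cc1 | intermediate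
9 | (E)-[3-bromo-4,6-dimethoxy-2-(4-methoxystyryl)phenyl][3,5-bis(tosyloxy)phenyl]methanone | COc1ccc(/C=C/c2c(Br)c(OC)cc(OC)c2C(=O)c2cc(OS(=O)(=O)c3ccc(C)cc3)cc(OS(=O)(=O)c3ccc(C)cc3)c2)cc1 | intermediate
10 | (E)-[3-bromo-6-hydroxy-4-methoxy-2-(4-methoxystyryl)phenyl][3,5-bis(tosyloxy)phenyl]methanone | COc1ccc(/C=C/c2c(Br)c(OC)cc(O)c2C(=O)c2cc(OS(=O)(=O)c3ccc(C)cc3)cc(OS(=O)(=O)c3ccc(C)cc3)c2)cc1 | intermediate
11 | 4-methoxybenzyl chloride | COc1ccc(CCl)cc1 | starting material
12 | (E)-[3-bromo-4-methoxy-6-(4-methoxybenzyloxy)-2-(4-methoxystyryl)phenyl][3,5-bis(tosyloxy)phenyl]methanone | COc1ccc(/C=C/c2c(Br)c(OC)cc(OCc3ccc(OC)cc3)c2C(=O)c2cc(OS(=O)(=O)c3ccc(C)cc3)cc(OS(=O)(=O)c3ccc(C)cc3)c2)cc1 | intermediate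
13 | N-unsubstituted hydrazone of ketone 12 (mixture of C=N isomers) | COc1ccc(/C=C/c2c(Br)c(OC)cc(OCc3ccc(OC)cc3)c2C(=NN)c2cc(OS(=O)(=O)c3ccc(C)cc3)cc(OS(=O)(=O)c3ccc(C)cc3)c2)cc1 | intermediate
14 | (E)-[3-bromo-4-methoxy-6-(4-methoxybenzyloxy)-2-(4-methoxystyryl)phenyl][3,5-bis(tosyloxy)phenyl]diazomethane (not isolated) | COc1ccc(/C=C/c2c(Br)c(OC)cc(OCc3ccc(OC)cc3)c2C(=[N+]=[N-])c2cc(OS(=O)(=O)c3ccc(C)cc3)cc(OS(=O)(=O)c3ccc(C)cc3)c2)cc1 | intermediate
15 | cis-(2R,3S)-5-bromo-6-methoxy-2-(4-methoxyphenyl)-4-[(E)-4-methoxystyryl]-3-[3,5-bis(tosyloxy)phenyl]-2,3-dihydrobenzofuran | COc1ccc(/C=C/c2c(Br)c(OC)cc3c2[C@H](c2cc(OS(=O)(=O)c4ccc(C)cc4)cc(OS(=O)(=O)c4ccc(C)cc4)c2)[C@H](c2ccc(OC)cc2)O3)cc1 | intermediate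
16 | 3,5-dimethoxybenzoyl chloride | COc1cc(C(=O)Cl)cc(OC)c1 | starting material
17 | 5-lithio analogue of 15 (lithium in place of bromine, not isolated) | COc1ccc(/C=C/c2c([Li])c(OC)cc3c2[C@H](c2cc(OS(=O)(=O)c4ccc(C)cc4)cc(OS(=O)(=O)c4ccc(C)cc4)c2)[C@H](c2ccc(OC)cc2)O3)cc1 | intermediate
18 | cis-(2R,3S)-5-(3,5-dimethoxybenzoyl)-6-methoxy-2-(4-methoxyphenyl)-4-[(E)-4-methoxystyryl]-3-[3,5-bis(tosyloxy)phenyl]-2,3-dihydrobenzofuran | COc1ccc(/C=C/c2c(C(=O)c4cc(OC)cc(OC)c4)c(OC)cc3c2[C@H](c2cc(OS(=O)(=O)c4ccc(C)cc4)cc(OS(=O)(=O)c4ccc(C)cc4)c2)[C@H](c2ccc(OC)cc2)O3)cc1 | intermediate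
19 | ring-opened 4-methoxybenzylic cation from 18 (furan C2–O bond broken, ring B oxygen bound to BF3, C3 unchanged; not isolated) | COc1ccc(/C=C/c2c(C(=O)c4cc(OC)cc(OC)c4)c(OC)cc(O[B-](F)(F)F)c2[C@H](c2cc(OS(=O)(=O)c4ccc(C)cc4)cc(OS(=O)(=O)c4ccc(C)cc4)c2)[CH+]c2ccc(OC)cc2)cc1 | intermediate
20 | indanyl cation: all-trans 1,2,3-trisubstituted indane with the 4-methoxybenzylic cation on the C1 side chain, ring A still open, ring B oxygen bound to BF3 (not isolated) | COc1ccc([CH+][C@@H]2c3c(C(=O)c4cc(OC)cc(OC)c4)c(OC)cc(O[B-](F)(F)F)c3[C@H](c3cc(OS(=O)(=O)c4ccc(C)cc4)cc(OS(=O)(=O)c4ccc(C)cc4)c3)[C@H]2c2ccc(OC)cc2)cc1 | intermediate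
21 | target pentamethyl ether bis-tosylate: 10,11-dihydro-5H-dibenzo[a,d]cyclohepten-5-one with an indane fused across C11 and the neighbouring ring B carbon; methyl ethers on both ring A oxygens, on the ring B oxygen ortho to the ketone and on both 4-oxyphenyl groups; tosylates on the 3,5-dioxyphenyl group at indane C3; free ring B phenol ortho to C3; methine S, indane 1R,2S,3S | O=C1c2cc(OC)cc(OC)c2[C@H](c2ccc(OC)cc2)[C@@H]2c3c1c(OC)cc(O)c3[C@H](c1cc(OS(=O)(=O)c4ccc(C)cc4)cc(OS(=O)(=O)c4ccc(C)cc4)c1)[C@H]2c1ccc(OC)cc1 | intermediate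
22 | target pentamethyl ether: as 21 with a 3,5-dihydroxyphenyl group at indane C3; methine S, indane 1R,2S,3S | O=C1c2cc(OC)cc(OC)c2[C@H](c2ccc(OC)cc2)[C@@H]2c3c1c(OC)cc(O)c3[C@H](c1cc(O)cc(O)c1)[C@H]2c1ccc(OC)cc1 | intermediate
23 | CNP0116600.1: octahydroxy indane-fused dibenzocycloheptenone; methine S, indane 1R,2S,3S | O=C1c2cc(O)cc(O)c2[C@H](c2ccc(O)cc2)[C@@H]2c3c1c(O)cc(O)c3[C@H](c1cc(O)cc(O)c1)[C@H]2c1ccc(O)cc1 | target

**Step count**

Total: 13 steps. Longest linear sequence: 12 steps (steps 1, 2 and 4 to 13, from 1).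

**Steps most likely to fail**

Step 11. Three processes may divert the cascade:
- loss of the C3 proton from the ring-opened cation (an elimination that erases the catalytically set centre);
- poor facial selectivity in the 5-exo closure;
- interception of the second cation by the ketone oxygen (a cyclic oxocarbenium resting state) or by an outside nucleophile in place of ring A.

Fallback, setting out from 18 and coming back at 21: the cascade is divided into two known operations. Solvolytic ring opening of 18 with camphorsulfonic acid in MeOH/CH2Cl2 at 0 °C to rt lets methanol intercept the cation after the 5-exo closure. This gives the indanyl benzylic methyl ether F1 (both epimers at the CH–OMe carbon are usable). The isolated ether is then re-ionised on its own (TsOH·H2O, CH2Cl2/hexafluoroisopropanol, rt), so that the seven-membered ring closes in a separate Friedel–Crafts alkylation under conditions chosen for that bond alone, giving 21.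

Step 9. The diazo group or the carbene may be consumed by the neighbouring styryl unit (electrocyclisation of the diazo compound onto the alkene, or carbene addition to it) before insertion into the ether C–H bond. Fallback, setting out from 12 and coming back at 15: the styryl unit is kept out of the carbene step.
- Lemieux–Johnson cleavage of the alkene of 12 (OsO4 cat., NaIO4, 2,6-lutidine, dioxane/H2O) gives the keto aldehyde F2.
- The aldehyde alone is masked as its 1,3-dioxolane F3 (1,2-bis(trimethylsilyloxy)ethane, TMSOTf cat., CH2Cl2, −78 °C); the diaryl ketone is too hindered to ketalise.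
- Condensation with N2H4·H2O in EtOH gives the hydrazone F4, MnO2 gives the diazo compound F5, and the same insertion with Rh2(PTAD)4 of the appropriate handedness gives the cis-(2R,3S) dihydrobenzofuran acetal F6.
- Mild hydrolysis (pyridinium p-toluenesulfonate, acetone/H2O) frees the aldehyde F7.
- Horner–Wadsworth–Emmons olefination with 3 (KOt-Bu, THF, 0 °C) puts the (E)-4-methoxystyryl group back and gives 15.

If this line were adopted from the outset, the aldehyde would be carried from 2 without building the stilbene first.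

Step 8. Condensation at the doubly ortho-substituted carbonyl group may stay incomplete, and prolonged heating with hydrazine may cleave the aryl sulfonates. Fallback, setting out from 12 and coming back at 13: the hydrazone nitrogen is delivered without free hydrazine or heat. Treatment of 12 with 1,2-bis(tert-butyldimethylsilyl)hydrazine and Sc(OTf)3 (cat.) in CHCl3 at rt to 50 °C gives the N-silyl hydrazone F8. Desilylation with n-Bu4NF in THF at 0 °C then gives 13.

**Further compounds**

F1 | step 11 | indanyl benzylic methyl ether: all-trans indane as in 21, C1 side chain CH(OMe)(4-methoxyphenyl) as an epimer mixture, ring A not yet bonded, ring B phenol free | COc1ccc(C(OC)[C@@H]2c3c(C(=O)c4cc(OC)cc(OC)c4)c(OC)cc(O)c3[C@H](c3cc(OS(=O)(=O)c4ccc(C)cc4)cc(OS(=O)(=O)c4ccc(C)cc4)c3)[C@H]2c2ccc(OC)cc2)cc1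
F2 | step 9 | [3-bromo-2-formyl-4-methoxy-6-(4-methoxybenzyloxy)phenyl][3,5-bis(tosyloxy)phenyl]methanone | COc1ccc(COc2cc(OC)c(Br)c(C=O)c2C(=O)c2cc(OS(=O)(=O)c3ccc(C)cc3)cc(OS(=O)(=O)c3ccc(C)cc3)c2)cc1
F3 | step 9 | [3-bromo-2-(1,3-dioxolan-2-yl)-4-methoxy-6-(4-methoxybenzyloxy)phenyl][3,5-bis(tosyloxy)phenyl]methanone | COc1ccc(COc2cc(OC)c(Br)c(C3OCCO3)c2C(=O)c2cc(OS(=O)(=O)c3ccc(C)cc3)cc(OS(=O)(=O)c3ccc(C)cc3)c2)cc1
F4 | step 9 | N-unsubstituted hydrazone of ketone F3 | COc1ccc(COc2cc(OC)c(Br)c(C3OCCO3)c2C(=NN)c2cc(OS(=O)(=O)c3ccc(C)cc3)cc(OS(=O)(=O)c3ccc(C)cc3)c2)cc1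
F5 | step 9 | [3-bromo-2-(1,3-dioxolan-2-yl)-4-methoxy-6-(4-methoxybenzyloxy)phenyl][3,5-bis(tosyloxy)phenyl]diazomethane | COc1ccc(COc2cc(OC)c(Br)c(C3OCCO3)c2C(=[N+]=[N-])c2cc(OS(=O)(=O)c3ccc(C)cc3)cc(OS(=O)(=O)c3ccc(C)cc3)c2)cc1
F6 | step 9 | cis-(2R,3S)-5-bromo-4-(1,3-dioxolan-2-yl)-6-methoxy-2-(4-methoxyphenyl)-3-[3,5-bis(tosyloxy)phenyl]-2,3-dihydrobenzofuran | O1CCOC1c1c(Br)c(OC)cc2c1[C@H](c1cc(OS(=O)(=O)c3ccc(C)cc3)cc(OS(=O)(=O)c3ccc(C)cc3)c1)[C@H](c1ccc(OC)cc1)O2
F7 | step 9 | cis-(2R,3S)-5-bromo-4-formyl-6-methoxy-2-(4-methoxyphenyl)-3-[3,5-bis(tosyloxy)phenyl]-2,3-dihydrobenzofuran | O=Cc1c(Br)c(OC)cc2c1[C@H](c1cc(OS(=O)(=O)c3ccc(C)cc3)cc(OS(=O)(=O)c3ccc(C)cc3)c1)[C@H](c1ccc(OC)cc1)O2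
F8 | step 8 | N-(tert-butyldimethylsilyl)hydrazone of ketone 12 | COc1ccc(/C=C/c2c(Br)c(OC)cc(OCc3ccc(OC)cc3)c2C(=NN[Si](C)(C)C(C)(C)C)c2cc(OS(=O)(=O)c3ccc(C)cc3)cc(OS(=O)(=O)c3ccc(C)cc3)c2)cc1
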